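The indene numbering of the target is used. Everything rests on making the C3–C3a bond of the cyclopentene (ring B) by 5-exo attack of a C3 vinyllithium on an open-chain tiglate: C3a is the β-carbon of the C4 carboxyl group, so this closure sets the trans ring junction and delivers the C4 ester enolate. Because the ester alcohol is the chiral allyl unit that carries C5, silylation and [3,3] shift in the same flask join the two quaternary carbons C4–C5 and unmask the acid. The precursor is an acyclic (Z)-iodoalkenyl dienoate of an enynol; ring A is closed afterwards by metathesis and the styryl group is added last.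

Key step: step 13

Assumption: in step 4 the (R,R)-controller is taken to select the chair that leads to (2S,3R)-6; if the sense of induction is the reverse, the (S,S)-controller is used and nothing else changes.

Step 1
Reactants: 1 glyoxal (40% in water)
Product: 2 dimethyl (2E,4E)-2,5-dimethylhexa-2,4-dienedioate
Conditions: Ph3P=C(Me)CO2Me (2.2 equiv), CH2Cl2, 0 °C to rt
Reagents that add atoms: methyl 2-(triphenylphosphoranylidene)propanoate, COC(=O)C(C)=P(c1ccccc1)(c1ccccc1)c1ccccc1
Why: Double Wittig olefination of the dialdehyde with a stabilised ylide should give the (E,E)-diene diester, since such ylides are E-selective.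

Step 2
Reactants: 2 dimethyl (2E,4E)-2,5-dimethylhexa-2,4-dienedioate
Product: 3 methyl (2E,4E)-6-hydroxy-2,5-dimethylhexa-2,4-dienoate
Conditions: i-Bu2AlH (2.0 equiv), CH2Cl2, −78 °C; aq. potassium sodium tartrate
Reagents that add atoms: none
Why: Partial hydride reduction of one of two equivalent ester groups (statistical desymmetrisation, helped by the lower electrophilicity of the dienoate once one end is an aluminium alkoxide), with unchanged 2 recycled.

Step 3
Reactants: 3 methyl (2E,4E)-6-hydroxy-2,5-dimethylhexa-2,4-dienoate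
Product: 4 methyl (2E,4E)-2,5-dimethyl-6-(propanoyloxy)hexa-2,4-dienoate
Conditions: EtCOCl, pyridine, DMAP (cat.), CH2Cl2, 0 °C
Reagents that add atoms: propanoyl chloride, CCC(=O)Cl
Why: O-Acylation of the primary allylic alcohol by an acid chloride under nucleophilic catalysis; no stereocentre is involved.

Step 4
Reactants: 4 methyl (2E,4E)-2,5-dimethyl-6-(propanoyloxy)hexa-2,4-dienoate
Product: 6 (2S,3R,4E)-6-methoxy-2,5-dimethyl-6-oxo-3-(prop-1-en-2-yl)hex-4-enoic acid, via boron ketene acetal 5 (not isolated)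
Conditions: (4R,5R)-2-bromo-1,3-bis{[3,5-bis(trifluoromethyl)phenyl]sulfonyl}-4,5-diphenyl-1,3,2-diazaborolidine (1.1 equiv), Et3N, toluene–hexane, −78 °C, then −20 °C to 4 °C; aq. work-up
Reagents that add atoms: none
Why: Enantioselective ester-enolate Claisen rearrangement through the chiral O-boron ketene acetal: the (E)-O-enolate and the (E)-allyl unit react through a chair, which fixes the relative configuration of C2 and C3, and the C2-symmetric sulfonamide ligand on boron selects one of the two mirror-image chairs, which fixes the absolute configuration.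

Step 5
Reactants: 6 (2S,3R,4E)-6-methoxy-2,5-dimethyl-6-oxo-3-(prop-1-en-2-yl)hex-4-enoic acid
Product: 8 methyl (2E,4R,5S)-2,5-dimethyl-6-oxo-4-(prop-1-en-2-yl)hex-2-enoate, via acid chloride 7 (not isolated)
Conditions: (COCl)2, DMF (cat.), CH2Cl2, 0 °C; then LiAlH(O-t-Bu)3, THF, −78 °C
Reagents that add atoms: none
Why: Acyl chloride formation followed by low-temperature hydride transfer from the hindered alkoxyaluminium hydride (partial reduction of an acid chloride), which should stop at the aldehyde and leave the methyl ester and the α-stereocentre untouched.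

Step 6
Reactants: 8 methyl (2E,4R,5S)-2,5-dimethyl-6-oxo-4-(prop-1-en-2-yl)hex-2-enoate
Product: 9 methyl (2E,4S,5S,6Z)-7-iodo-2,5-dimethyl-4-(prop-1-en-2-yl)octa-2,6-dienoate
Conditions: EtPPh3I, n-BuLi, THF, rt; I2, −78 °C; NaN(SiMe3)2, −20 °C; then 8, −78 °C to −20 °C
Reagents that add atoms: ethyltriphenylphosphonium iodide, CC[P+](c1ccccc1)(c1ccccc1)c1ccccc1.[I-]; iodine, II
Why: Stork–Zhao olefination, in which the α-iodo ylide reacts with the aldehyde under kinetic control and should give the (Z)-iodoalkene with iodine cis to the chain.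

Step 7
Reactants: 9 methyl (2E,4S,5S,6Z)-7-iodo-2,5-dimethyl-4-(prop-1-en-2-yl)octa-2,6-dienoate
Product: 10 (2E,4S,5S,6Z)-7-iodo-2,5-dimethyl-4-(prop-1-en-2-yl)octa-2,6-dienoic acid
Conditions: LiOH, THF–MeOH–H2O (3:1:1), 0 °C to rt; aq. HCl to pH 3
Reagents that add atoms: lithium hydroxide, [Li+].[OH-]
Why: Saponification of the methyl enoate by hydroxide; the vinyl iodide, the alkenes and both stereocentres should survive these mild conditions.

Step 8
Reactants: 11 (2R)-but-3-yn-2-ol
Product: 12 (2R)-4-bromobut-3-yn-2-ol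
Conditions: N-bromosuccinimide, AgNO3 (10 mol%), acetone, rt
Reagents that add atoms: N-bromosuccinimide, O=C1CCC(=O)N1Br
Why: Silver-catalysed electrophilic bromination of the terminal alkyne C–H; the carbinol centre is not involved.

Step 9
Reactants: 12 (2R)-4-bromobut-3-yn-2-ol
Product: 13 (2R)-hepta-3,5-diyn-2-ol
Conditions: propyne (excess), CuCl (5 mol%), NH2OH·HCl, aq. EtNH2, MeOH, 0 °C
Reagents that add atoms: propyne, CC#C
Why: Cadiot–Chodkiewicz coupling of the bromoalkyne with a terminal alkyne under CuCl catalysis should give the unsymmetrical 1,3-diyne.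

Step 10
Reactants: 13 (2R)-hepta-3,5-diyn-2-ol
Product: 15 (2R,3Z)-4-iodohept-3-en-5-yn-2-ol, via cyclic alkenylalanate 14 (not isolated)
Conditions: NaAlH2(OCH2CH2OMe)2, THF, 0 °C to rt; EtOAc; then I2, THF, −78 °C to 0 °C
Reagents that add atoms: iodine, II
Why: Hydroxyl-directed trans-hydroalumination of the propargylic triple bond only (hydride to the near carbon, aluminium on the far carbon in a five-membered alanate) and iodinolysis with retention, so that iodine ends cis to the carbinol carbon.

Step 11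
Reactants: 15 (2R,3Z)-4-iodohept-3-en-5-yn-2-ol
Product: 16 (2R,3E)-4-ethylhept-3-en-5-yn-2-ol
Conditions: Et2Zn (2.5 equiv), PdCl2(dppf) (5 mol%), THF, 50 °C
Reagents that add atoms: diethylzinc, CC[Zn]CC
Why: Negishi cross-coupling of the alkenyl iodide with an alkylzinc proceeds with retention, so ethyl takes the place cis to the carbinol carbon.

Step 12
Reactants: 10 (2E,4S,5S,6Z)-7-iodo-2,5-dimethyl-4-(prop-1-en-2-yl)octa-2,6-dienoic acid; 16 (2R,3E)-4-ethylhept-3-en-5-yn-2-ol
Product: 18 (2R,3E)-4-ethylhept-3-en-5-yn-2-yl (2E,4S,5S,6Z)-7-iodo-2,5-dimethyl-4-(prop-1-en-2-yl)octa-2,6-dienoate, via mixed anhydride 17 (not isolated)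
Conditions: 2,4,6-Cl3C6H2COCl, Et3N, THF, rt; then 16, DMAP, toluene, rt
Reagents that add atoms: none
Why: Yamaguchi esterification through the mixed anhydride acylates the alcohol at oxygen, so the carbinol configuration and all alkene geometries are kept.

Step 13
Reactants: 18 (2R,3E)-4-ethylhept-3-en-5-yn-2-yl (2E,4S,5S,6Z)-7-iodo-2,5-dimethyl-4-(prop-1-en-2-yl)octa-2,6-dienoate
Product: 23 (2R,3R,4E)-2-[(1R,4R,5S)-2,4-dimethyl-5-(prop-1-en-2-yl)cyclopent-2-en-1-yl]-3-ethyl-2-methyl-3-(prop-1-yn-1-yl)hex-4-enoic acid, via vinyllithium 19 (not isolated), via lithium enolate 20 (not isolated), via silyl ketene acetal 21 (not isolated), via trimethylsilyl ester 22 (not isolated)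
Conditions: t-BuLi (2.1 equiv), THF–Et2O–pentane (4:1:1), −100 °C to −78 °C; Me3SiCl–Et3N, DMPU, −78 °C to rt; then toluene, 80 °C; aq. citric acid
Reagents that add atoms: none
Why: Iodine–lithium exchange, which at −100 °C should be much faster than carbonyl attack, gives vinyllithium 19, which adds 5-exo-trig to the β-carbon of the tiglate (a halogen–metal-exchange-initiated intramolecular Michael addition) and so closes ring B through its C(sp2)–C(sp3) bond. The new ring-junction centre is set by a chair-like closure in which the methyl and isopropenyl groups of the tether are pseudo-equatorial, which places the ester-bearing arm trans to isopropenyl and cis to methyl; a closure onto a preformed six-membered ring could only give the cis junction. Addition through the lithium-chelated s-cis enoate should give enolate 20 with O–Li cis to the ring, and silylation fixes this geometry in ketene acetal 21. On warming, 21 undergoes the Ireland–Claisen [3,3] shift (closest precedent: tandem conjugate addition–ester-enolate Claisen rearrangement) through a chair with the carbinol methyl equatorial and the ethyl group axial, the other chair being excluded by a 1,3-diaxial methyl–ethyl contact; this transfers the carbinol configuration to both quaternary carbons, and hydrolysis of 22 leaves the acid. The step needs exchange over carbonyl addition, 1,4- over 1,2-attack (secured by ring size) and a single enolate geometry, the last being the main risk.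

Step 14
Reactants: 23 (2R,3R,4E)-2-[(1R,4R,5S)-2,4-dimethyl-5-(prop-1-en-2-yl)cyclopent-2-en-1-yl]-3-ethyl-2-methyl-3-(prop-1-yn-1-yl)hex-4-enoic acid
Product: 24 (1R,3aR,4R,5R,7aS)-5-ethyl-1,3,4,7-tetramethyl-5-(prop-1-yn-1-yl)-3a,4,5,7a-tetrahydro-1H-indene-4-carboxylic acid
Conditions: second-generation Hoveyda–Grubbs catalyst RuCl2(H2IMes)(=CH-C6H4-2-O-i-Pr) (10 mol%), toluene (2 mM), 80 °C, argon purge
Reagents that add atoms: none
Why: Ring-closing metathesis between the propenyl and isopropenyl groups should close ring A as the trisubstituted cyclohexene with loss of propene; the alkyne cannot ring-close with the carbene (only three- or four-membered rings would result) and no stereocentre is touched.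

Step 15
Reactants: 24 (1R,3aR,4R,5R,7aS)-5-ethyl-1,3,4,7-tetramethyl-5-(prop-1-yn-1-yl)-3a,4,5,7a-tetrahydro-1H-indene-4-carboxylic acid
Product: 26 (1R,3aR,4R,5S,7aS)-5-ethyl-1,3,4,7-tetramethyl-5-[(1E,3E)-2-methyl-4-phenylbuta-1,3-dien-1-yl]-3a,4,5,7a-tetrahydro-1H-indene-4-carboxylic acid, via alkenylzirconocene 25 (not isolated)
Conditions: Cp2Zr(H)Cl (3 equiv), THF, rt to 40 °C; then ZnCl2, Pd(PPh3)4 (5 mol%), (E)-PhCH=CHBr, THF, rt; aq. HCl
Reagents that add atoms: (E)-(2-bromoethenyl)benzene, Br/C=C/c1ccccc1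
Why: syn-Hydrozirconation of the internal alkyne puts zirconium on the less hindered methyl-bearing carbon, and Negishi coupling after transmetalation to zinc keeps both alkene geometries, which should give the (1E,3E)-diene; the first equivalent of hydride is consumed by the acid.

Compound list

1 | glyoxal | O=CC=O | starting material
2 | dimethyl (2E,4E)-2,5-dimethylhexa-2,4-dienedioate | COC(=O)/C(C)=C/C=C(\C)C(=O)OC | intermediate
3 | methyl (2E,4E)-6-hydroxy-2,5-dimethylhexa-2,4-dienoate | COC(=O)/C(C)=C/C=C(\C)CO | intermediate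
4 | methyl (2E,4E)-2,5-dimethyl-6-(propanoyloxy)hexa-2,4-dienoate | COC(=O)/C(C)=C/C=C(\C)COC(=O)CC | intermediate
5 | O-boron ketene acetal of 4: (E)-O-enolate of the propanoate (methyl trans to O–B), boron in the (4R,5R)-1,3-bis{[3,5-bis(trifluoromethyl)phenyl]sulfonyl}-4,5-diphenyl-1,3,2-diazaborolidine ring | C/C=C(/OB1N(S(=O)(=O)c2cc(cc(c2)C(F)(F)F)C(F)(F)F)[C@H](c2ccccc2)[C@@H](c2ccccc2)N1S(=O)(=O)c1cc(cc(c1)C(F)(F)F)C(F)(F)F)OC/C(C)=C/C=C(\C)C(=O)OC | intermediate
6 | (2S,3R,4E)-6-methoxy-2,5-dimethyl-6-oxo-3-(prop-1-en-2-yl)hex-4-enoic acid | COC(=O)/C(C)=C/[C@@H](C(C)=C)[C@H](C)C(=O)O | intermediate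
7 | methyl (2E,4R,5S)-6-chloro-2,5-dimethyl-6-oxo-4-(prop-1-en-2-yl)hex-2-enoate (acid chloride of 6) | COC(=O)/C(C)=C/[C@@H](C(C)=C)[C@H](C)C(Cl)=O | intermediate
8 | methyl (2E,4R,5S)-2,5-dimethyl-6-oxo-4-(prop-1-en-2-yl)hex-2-enoate | COC(=O)/C(C)=C/[C@@H](C(C)=C)[C@H](C)C=O | intermediate
9 | methyl (2E,4S,5S,6Z)-7-iodo-2,5-dimethyl-4-(prop-1-en-2-yl)octa-2,6-dienoate | COC(=O)/C(C)=C/[C@@H](C(C)=C)[C@H](C)/C=C(/C)I | intermediate
10 | (2E,4S,5S,6Z)-7-iodo-2,5-dimethyl-4-(prop-1-en-2-yl)octa-2,6-dienoic acid | OC(=O)/C(C)=C/[C@@H](C(C)=C)[C@H](C)/C=C(/C)I | intermediate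
11 | (2R)-but-3-yn-2-ol | C[C@@H](O)C#C | starting material
12 | (2R)-4-bromobut-3-yn-2-ol | C[C@@H](O)C#CBr | intermediate
13 | (2R)-hepta-3,5-diyn-2-ol | C[C@@H](O)C#CC#CC | intermediate
14 | sodium cyclic alkenylalanate from 13: five-membered ring O–Al–C4=C3–C2 with aluminium on C4, two 2-methoxyethoxy ligands, (R) at C2 | C[C@H]1O[Al-](OCCOC)(OCCOC)C(C#CC)=C1.[Na+] | intermediate
15 | (2R,3Z)-4-iodohept-3-en-5-yn-2-ol | C[C@@H](O)/C=C(\I)C#CC | intermediate
16 | (2R,3E)-4-ethylhept-3-en-5-yn-2-ol | C[C@@H](O)/C=C(\CC)C#CC | intermediate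
17 | (2E,4S,5S,6Z)-7-iodo-2,5-dimethyl-4-(prop-1-en-2-yl)octa-2,6-dienoic 2,4,6-trichlorobenzoic anhydride | O=C(OC(=O)/C(C)=C/[C@@H](C(C)=C)[C@H](C)/C=C(/C)I)c1c(Cl)cc(Cl)cc1Cl | intermediate
18 | (2R,3E)-4-ethylhept-3-en-5-yn-2-yl (2E,4S,5S,6Z)-7-iodo-2,5-dimethyl-4-(prop-1-en-2-yl)octa-2,6-dienoate | C[C@@H](OC(=O)/C(C)=C/[C@@H](C(C)=C)[C@H](C)/C=C(/C)I)/C=C(\CC)C#CC | intermediate
19 | vinyllithium from 18: lithium in place of iodine, alkene geometry kept | C[C@@H](OC(=O)/C(C)=C/[C@@H](C(C)=C)[C@H](C)/C=C(/C)[Li])/C=C(\CC)C#CC | intermediate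
20 | lithium ester enolate after ring closure: trans,trans-trisubstituted cyclopentenyl group on the enolate carbon, O–Li cis to the ring, allyloxy cis to methyl | C[C@@H](O/C(O[Li])=C(\C)[C@@H]1[C@@H](C(C)=C)[C@H](C)C=C1C)/C=C(\CC)C#CC | intermediate
21 | trimethylsilyl ketene acetal of the same geometry (O–Si cis to the ring) | C[C@@H](O/C(O[Si](C)(C)C)=C(\C)[C@@H]1[C@@H](C(C)=C)[C@H](C)C=C1C)/C=C(\CC)C#CC | intermediate
22 | trimethylsilyl ester of 23 | C/C=C/[C@](CC)(C#CC)[C@](C)(C(=O)O[Si](C)(C)C)[C@@H]1[C@@H](C(C)=C)[C@H](C)C=C1C | intermediate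
23 | (2R,3R,4E)-2-[(1R,4R,5S)-2,4-dimethyl-5-(prop-1-en-2-yl)cyclopent-2-en-1-yl]-3-ethyl-2-methyl-3-(prop-1-yn-1-yl)hex-4-enoic acid | C/C=C/[C@](CC)(C#CC)[C@](C)(C(=O)O)[C@@H]1[C@@H](C(C)=C)[C@H](C)C=C1C | intermediate
24 | (1R,3aR,4R,5R,7aS)-5-ethyl-1,3,4,7-tetramethyl-5-(prop-1-yn-1-yl)-3a,4,5,7a-tetrahydro-1H-indene-4-carboxylic acid | CC[C@]1(C#CC)C=C(C)[C@H]2[C@H](C)C=C(C)[C@@H]2[C@@]1(C)C(=O)O | intermediate
25 | alkenylzirconocene chloride from 24: Cp2Zr(Cl) on the methyl-bearing alkene carbon and trans to the ring, carboxyl group as its zirconocene chloride carboxylate | CC[C@]1(/C=C(C)/[Zr](Cl)(C3C=CC=C3)C3C=CC=C3)C=C(C)[C@H]2[C@H](C)C=C(C)[C@@H]2[C@@]1(C)C(=O)O[Zr](Cl)(C3C=CC=C3)C3C=CC=C3 | intermediate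
26 | (1R,3aR,4R,5S,7aS)-5-ethyl-1,3,4,7-tetramethyl-5-[(1E,3E)-2-methyl-4-phenylbuta-1,3-dien-1-yl]-3a,4,5,7a-tetrahydro-1H-indene-4-carboxylic acid (CNP0103503.1) | CC[C@]1(/C=C(C)/C=C/c2ccccc2)C=C(C)[C@H]2[C@H](C)C=C(C)[C@@H]2[C@@]1(C)C(=O)O | target

Total step count: 15. Longest linear sequence: 11 steps (steps 1–7 and 12–15).

Steps most likely to fail

Step 13. The alkyllithium may attack the ester carbonyl in competition with iodine–lithium exchange. Both enolate geometries may form, which would erode the configuration at the two quaternary carbons. The [3,3] shift between two fully substituted termini may be slow enough for the ketene acetal to be lost. The fallback separates ring closure from enolate formation and sets out from 18. A tin hydride radical chain (Bu3SnH, AIBN, benzene, 80 °C, slow addition) closes the same C3–C3a bond by 5-exo-trig attack of the vinyl radical on the enoate, through the same chair-like arrangement. It should give the saturated ester (2R,3E)-4-ethylhept-3-en-5-yn-2-yl 2-[(1S,4R,5S)-2,4-dimethyl-5-(prop-1-en-2-yl)cyclopent-2-en-1-yl]propanoate F1 as C2 epimers, which does not matter. Enolisation of F1 with LiN(i-Pr)2 in THF–DMPU at −78 °C goes through an open transition state that places O–Li cis to the larger α-substituent. Trapping with Me3SiCl should then give ketene acetal 21, where the fallback comes back to the route.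

Step 14. Initiation at two hindered alkenes may be slow, and the catalyst may be consumed by intermolecular enyne metathesis at the propynyl group. The fallback removes the alkyne before ring closure and sets out from 23. Hydrozirconation (Cp2Zr(H)Cl, 2.2 equiv, THF, 0 °C to rt, to limit attack on the isopropenyl group) followed by iodinolysis should give (2R,3R,4E)-2-[(1R,4R,5S)-2,4-dimethyl-5-(prop-1-en-2-yl)cyclopent-2-en-1-yl]-3-ethyl-3-[(1E)-2-iodoprop-1-en-1-yl]-2-methylhex-4-enoic acid F2. Its trisubstituted alkenyl iodide is inert toward the ruthenium carbene, so ring-closing metathesis under the conditions of step 14 should give (1R,3aR,4R,5R,7aS)-5-ethyl-5-[(1E)-2-iodoprop-1-en-1-yl]-1,3,4,7-tetramethyl-3a,4,5,7a-tetrahydro-1H-indene-4-carboxylic acid F3. Suzuki coupling of F3 with (E)-styrylboronic acid (Pd(PPh3)4, K2CO3, THF–H2O, 60 °C) proceeds with retention and comes back to the route at 26.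

Step 4. The [3,3] shift of the boron ketene acetal may be slow because the allyl unit is an electron-poor dienoate, and the controller may not distinguish the two chairs well enough. The fallback replaces asymmetric induction by resolution and sets out from 4. An achiral Ireland–Claisen rearrangement (LiN(i-Pr)2, THF, −78 °C; Me3SiCl; warm to rt; aq. acid) uses the same (E)-O-enolate and chair. It should give rac-(2S*,3R*,4E)-6-methoxy-2,5-dimethyl-6-oxo-3-(prop-1-en-2-yl)hex-4-enoic acid F4 with the same relative configuration. Crystallisation with 1-phenylethylamine of the handedness that makes the salt of the (2S,3R)-acid the less soluble one should give 1-phenylethan-1-aminium (2S,3R,4E)-6-methoxy-2,5-dimethyl-6-oxo-3-(prop-1-en-2-yl)hex-4-enoate F5. Acidification of F5 comes back to the route at 6.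

Further compounds

F1 | step 13 | (2R,3E)-4-ethylhept-3-en-5-yn-2-yl 2-[(1S,4R,5S)-2,4-dimethyl-5-(prop-1-en-2-yl)cyclopent-2-en-1-yl]propanoate (C2 epimers) | C[C@@H](OC(=O)C(C)[C@@H]1[C@@H](C(C)=C)[C@H](C)C=C1C)/C=C(\CC)C#CC
F2 | step 14 | (2R,3R,4E)-2-[(1R,4R,5S)-2,4-dimethyl-5-(prop-1-en-2-yl)cyclopent-2-en-1-yl]-3-ethyl-3-[(1E)-2-iodoprop-1-en-1-yl]-2-methylhex-4-enoic acid | C/C=C/[C@](CC)(/C=C(C)/I)[C@](C)(C(=O)O)[C@@H]1[C@@H](C(C)=C)[C@H](C)C=C1C
F3 | step 14 | (1R,3aR,4R,5R,7aS)-5-ethyl-5-[(1E)-2-iodoprop-1-en-1-yl]-1,3,4,7-tetramethyl-3a,4,5,7a-tetrahydro-1H-indene-4-carboxylic acid | CC[C@]1(/C=C(C)/I)C=C(C)[C@H]2[C@H](C)C=C(C)[C@@H]2[C@@]1(C)C(=O)O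
F4 | step 4 | rac-(2S*,3R*,4E)-6-methoxy-2,5-dimethyl-6-oxo-3-(prop-1-en-2-yl)hex-4-enoic acid (both enantiomers) | COC(=O)/C(C)=C/[C@@H](C(C)=C)[C@H](C)C(=O)O.COC(=O)/C(C)=C/[C@H](C(C)=C)[C@@H](C)C(=O)O
F5 | step 4 | 1-phenylethan-1-aminium (2S,3R,4E)-6-methoxy-2,5-dimethyl-6-oxo-3-(prop-1-en-2-yl)hex-4-enoate (the structure does not show the hand of the amine) | COC(=O)/C(C)=C/[C@@H](C(C)=C)[C@H](C)C(=O)[O-].CC([NH3+])c1ccccc1
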